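Balance the substrate first, before any integration.

the same everywhere: substrate 42 mM

| charge | reagent in the second phase | remark | time | volume of the second phase over the first |
|---|---|---|---|---|
| winter | 126 mM | the very flask that is asked about, followed so far |  |  |
| autumn | 63 mM | run made earlier |  |  |
| flask | 126 mM |  | 12 d | 2.0 |

- winter (time / d: substrate / %, over-reacted product / %, target / %): 0.333: 0.3, 83.3, 0; 0.833: 0.2, 84.0, 0.1; 1.67: 0, 83.1, 0; 2.50: 0.1, 83.9, 0; 4.00: 0.1, 84.4, 0
- autumn (time / d: substrate / %, over-reacted product / %, target / %): 1.67: 0.7, 72.4, 0; 3.00: 0, 72.5, 0; 5.00: 0, 72.0, 0; 6.00: 0, 71.9, 0; 8.00: 0.2, 72.3, 0

(scatter of a reading: 0.3 percentage points)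

- percent here means substrate units held: one homo dimer counts as two
- in the second phase: reagent in the second phase; everything else is in the first
- charges count per volume of the first phase; a concentration in a rate is the amount of a species over the volume of its own phase; every rate counts per litre of the first phase
- what was read earlier has a scatter of 0.3 percentage points, one standard deviation
- candidate steps: reagent in the reaction phase <-> reagent in the second phase; substrate + reagent in the reaction phase -> target; reagent in the reaction phase + target -> over-reacted product; 2 substrate -> homo dimer
- the earlier runs hold the two phases in the same ratio of volumes as the flask asked about
- the reaction counts as stopped when no species that holds the substrate changes by six tenths of a point or more over the second half of the time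

- why nothing more happens at 12 d, or that something still does (it is still moving / all of the substrate has reacted / forward and back rates have come level)
- conversion of substrate at 12 d
- amount of over-reacted product at 12 d, in percent of the substrate charged

The winter run is the asked flask followed to 4.00 d. At its last reading substrate stood at 0.1% and target at 0%, so I split the charge into two shares: over-reacted product, which I averaged over the readings, and homo dimer, the remainder. I call homo dimer over over-reacted product, as fractions of the charge, the loss ratio L, a selectivity.

winter: over-reacted product 83.7%, homo dimer 16.3%, L = 0.194

autumn: over-reacted product 72.2%, homo dimer 27.8%, L = 0.385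

The autumn run had half the reagent and twice the ratio. I took as an assumption that the time the substrate lasts goes as substrate charge over reagent charge, which these two ratios fit. Homo dimer goes with substrate squared, and when I replaced the falling curve by its mean, that mean scaled with the charge squared. My rule, at this ratio of phase volumes, was that L goes as substrate charge squared over reagent charge.

The forecast gave all of the substrate has reacted, conversion 100% and over-reacted product 83.7%, saying “With no substrate or target left, nothing can change”.

The flask gave all of the substrate has reacted, conversion 100% and over-reacted product 83.9%.

    reagent in the reaction phase ⇌ reagent in the second phase, rate k1*([reagent in the reaction phase] - [reagent in the second phase]/K1) per volume of the first phase (partition coefficient = 1.40, kL = 4.80 × 10⁻⁴ s⁻¹)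
    substrate + reagent in the reaction phase → target (k = 0.240 M⁻¹ s⁻¹)
    reagent in the reaction phase + target → over-reacted product (k = 0.370 M⁻¹ s⁻¹)
    2 substrate → homo dimer (k = 0.00210 M⁻¹ s⁻¹)

At 12.0 d the flask held 16.1% homo dimer and 83.9% over-reacted product, so L was 0.192 against my 0.194. The answer moved by 5 points with substrate at 51.1 mM or reagent at 89.3 mM. For the neighbour flask charged with 25 mM of substrate, I scaled L to 0.0688, which means 93.6% over-reacted product. The neighbour flask gave 92.5%.

(The earlier runs and the new flask come from a simulation from invented constants; noise was put on by code.)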